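**Retrosynthetic overview**
1. The target comes from a tricyclic 9-oxo lactone with the C8 oxygen protected, by ketone reduction and ether cleavage.
2. Key step: in that tricycle the C7–C8 bond (ten-membered ring) and the O7–C19 bond (γ-lactone) are made together, by a reductive aldol macrocyclisation/lactonisation of an acyclic α-chloro-enal/ene-dione ester.
3. The cascade substrate is assembled on a cyclohexene core: a C3–C7 chloroalkenyl Grignard adds at C2, and a β-lithio-β-alkoxyacrylate acylates C9.
4. The cyclohexene (C1, C10, C11) comes from a catalytic enantioselective Diels–Alder reaction of a 2-siloxydiene with a formyl crotonate.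
5. Ring order: cyclohexene first; ten-membered carbocycle and lactone last, in one operation.

Atom labels C1–C20 follow briarane numbering: C1 quaternary ring-fusion carbon, C2 and C12 acetoxy carbons, C5=C6 chloroalkene, C7 lactone O–CH, C8/C9 diol carbons, C10 ring-fusion CH, C17(C18)–C19 the lactone CH(CH3)–C=O.

Assumption: the (R)-oxazaborolidinium catalyst (step 2) is taken to attack the face that gives the configurations drawn; if it shows the opposite facial sense, its mirror-image form is used. The DTBM-SEGPHOS enantiomer in step 14 is the one that gives the configurations drawn.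

**Route**

Step 1
Reactants: 1 pent-1-en-3-one
Product: 2 (Z)-triisopropyl(penta-1,3-dien-3-yloxy)silane
Conditions: TIPSOTf, Et3N, CH2Cl2, −78 → 0 °C
Reagents that add atoms: triisopropylsilyl triflate, CC(C)[Si](C(C)C)(C(C)C)OS(=O)(=O)C(F)(F)F
Why: Soft enolisation and O-silylation of the ethyl ketone (silyl enol ether formation) gives the (Z)-2-siloxydiene with the methyl group on the outside; no stereocentre is formed.

Step 2
Reactants: 2 (Z)-triisopropyl(penta-1,3-dien-3-yloxy)silane; 3 ethyl (E)-3-methyl-4-oxobut-2-enoate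
Product: 4 ethyl (1S,2R,6S)-6-formyl-2,6-dimethyl-3-[(triisopropylsilyl)oxy]cyclohex-3-ene-1-carboxylate
Conditions: (R)-o-tolyl-CBS-oxazaborolidine·HNTf2 (20 mol%), CH2Cl2, −78 → −40 °C
Reagents that add atoms: none
Why: Enantioselective Diels–Alder reaction with the cationic oxazaborolidine bound to the formyl group: the CH(CH3) diene terminus adds to the ester-bearing carbon (siloxy para to formyl), the E dienophile fixes formyl trans to ester, the α-methyl enal reacts formyl-exo/ester-endo so that the C11 methyl, the ester and the C1 methyl end up cis, and the catalyst blocks one enal face to set C1, C10 and C11 absolutely.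

Step 3
Reactants: 5 3,3-diethoxyprop-1-yne; 6 oxirane
Product: 8 5,5-diethoxypent-3-yn-1-ol, via lithium acetylide 7 (not isolated)
Conditions: n-BuLi, THF–DMPU, −78 → 0 °C
Reagents that add atoms: none
Why: Acetylide opening of the epoxide (alkynylation by epoxide ring opening) in a dipolar cosolvent gives the homopropargylic alcohol; no stereocentre.

Step 4
Reactants: 8 5,5-diethoxypent-3-yn-1-ol
Product: 9 5-bromo-1,1-diethoxypent-2-yne
Conditions: CBr4, PPh3, 2,6-lutidine (cat.), CH2Cl2, 0 °C
Reagents that add atoms: carbon tetrabromide, BrC(Br)(Br)Br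
Why: Appel bromination of the primary alcohol under buffered conditions leaves the acetal and the alkyne intact.

Step 5
Reactants: 9 5-bromo-1,1-diethoxypent-2-yne
Product: 11 (E)-5-bromo-2-chloro-1,1-diethoxy-3-methylpent-2-ene, via alkenylcopper 10 (not isolated)
Conditions: MeMgBr, CuBr·SMe2, Et2O, −30 °C; then NCS, −30 → 0 °C
Reagents that add atoms: methylmagnesium bromide, C[Mg]Br; N-chlorosuccinimide, O=C1CCC(=O)N1Cl
Why: syn-Carbocupration of the acetylenic acetal puts methyl on the remote carbon (C5) and copper next to the chelating acetal (C6), and stereoretentive chlorination of the alkenylcopper fixes CH3 cis to Cl, i.e. C4 cis to C7 as in the target.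

Step 6
Reactants: 11 (E)-5-bromo-2-chloro-1,1-diethoxy-3-methylpent-2-ene; 4 ethyl (1S,2R,6S)-6-formyl-2,6-dimethyl-3-[(triisopropylsilyl)oxy]cyclohex-3-ene-1-carboxylate
Product: 13 ethyl (1S,2R,6S)-6-[(1S,4E)-5-chloro-6,6-diethoxy-1-hydroxy-4-methylhex-4-en-1-yl]-2,6-dimethyl-3-[(triisopropylsilyl)oxy]cyclohex-3-ene-1-carboxylate, via Grignard reagent 12 (not isolated)
Conditions: Mg, THF, 40 °C; then 4, THF, −78 °C; aq NH4Cl at −78 °C
Reagents that add atoms: none
Why: Chemoselective Grignard 1,2-addition to the neopentyl aldehyde (ester and silyl enol ether are inert at −78 °C) under Felkin–Anh control, with the C10 methine anti to the nucleophile, the ring CH2 near the carbonyl oxygen and the methyl flanking the incoming reagent, gives the (2S)-carbinol.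

Step 7
Reactants: 13 (C2 carbinol with silyl enol ether, as above)
Product: 14 ethyl (1S,2R,6S)-6-[(1S,4E)-5-chloro-6,6-diethoxy-1-hydroxy-4-methylhex-4-en-1-yl]-2,6-dimethyl-3-oxocyclohex-4-ene-1-carboxylate
Conditions: Pd(OAc)2 (1.1 equiv), MeCN, 25 °C
Reagents that add atoms: none
Why: Saegusa–Ito oxidation: palladation of the silyl enol ether at C13 and β-hydride elimination from C14 give the C13=C14 enone regiospecifically under neutral conditions that do not epimerise C11.

Step 8
Reactants: 14 (enone, as above)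
Product: 15 ethyl (1S,2R,3S,6S)-6-[(1S,4E)-5-chloro-6,6-diethoxy-1-hydroxy-4-methylhex-4-en-1-yl]-3-hydroxy-2,6-dimethylcyclohex-4-ene-1-carboxylate
Conditions: NaBH4, CeCl3·7H2O, EtOH, −78 °C
Reagents that add atoms: none
Why: Luche 1,2-reduction in which hydride comes from the enone face opposite the axial C10 ester (the face of the C2 arm), giving the 12-epi alcohol (OH cis to the C11 methyl and the ester) that step 11 inverts.

Step 9
Reactants: 16 methyl propanoate; 17 methyl formate
Product: 19 methyl (E)-3-[(4-methoxybenzyl)oxy]-2-methylprop-2-enoate, via sodium enolate 18 (not isolated)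
Conditions: NaH, THF, 0 → 25 °C; then PMBCl, DMF, 25 °C
Reagents that add atoms: 4-methoxybenzyl chloride, COc1ccc(CCl)cc1
Why: Crossed Claisen formylation of the propanoate followed by O-alkylation (Williamson type) of the ambident sodium enolate in DMF gives the (E)-β-alkoxyacrylate.

Step 10
Reactants: 19 methyl (E)-3-[(4-methoxybenzyl)oxy]-2-methylprop-2-enoate; 15 (12-epi diol ester, as above)
Product: 22 methyl (E)-4-[(1S,2R,3S,6S)-6-[(1S,4E)-5-chloro-6,6-diethoxy-1-hydroxy-4-methylhex-4-en-1-yl]-3-hydroxy-2,6-dimethylcyclohex-4-en-1-yl]-3-[(4-methoxybenzyl)oxy]-2-methyl-4-oxobut-2-enoate, via vinyllithium 20 (not isolated), via magnesium alkoxide 21 (not isolated)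
Conditions: 19, LiN(i-Pr)2, THF, −95 °C; 15, i-PrMgCl (2.0 equiv), THF, −78 °C; combine, −95 → −60 °C; aq NH4Cl
Reagents that add atoms: none
Why: Ester-directed β-lithiation of the β-alkoxyacrylate (configuration retained) and acyl substitution at the C9 ester, where the cis 12-alkoxide can engage the ester as a bridged lactone and hold the adduct as a hemiketal alkoxide so that only one equivalent adds, give the (E)-ene-dione with C9 cis to the methyl ester; no stereocentre is formed and C10 is not enolised at this temperature.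

Step 11
Reactants: 22 (ene-dione diol, as above)
Product: 23 methyl (E)-4-[(1S,2R,3R,6S)-3-acetoxy-6-[(1S,4E)-5-chloro-6,6-diethoxy-1-hydroxy-4-methylhex-4-en-1-yl]-2,6-dimethylcyclohex-4-en-1-yl]-3-[(4-methoxybenzyl)oxy]-2-methyl-4-oxobut-2-enoate
Conditions: AcOH, DIAD, PPh3, toluene, 0 → 25 °C
Reagents that add atoms: acetic acid, CC(=O)O
Why: Mitsunobu reaction: acetate displaces the activated allylic 12-oxyphosphonium group by SN2 from the open ring face, inverting C12 to the target configuration and installing the 12-acetate, while the neopentyl 2-OH cannot be displaced.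

Step 12
Reactants: 23 (12-acetate with free 2-OH, as above)
Product: 24 methyl (E)-4-[(1S,2R,3R,6S)-3-acetoxy-6-[(1S,4E)-1-acetoxy-5-chloro-6,6-diethoxy-4-methylhex-4-en-1-yl]-2,6-dimethylcyclohex-4-en-1-yl]-3-[(4-methoxybenzyl)oxy]-2-methyl-4-oxobut-2-enoate
Conditions: Ac2O, DMAP, pyridine, CH2Cl2, 25 → 40 °C
Reagents that add atoms: acetic anhydride, CC(=O)OC(C)=O
Why: DMAP-catalysed acetylation of the one remaining, hindered secondary alcohol; the C2 configuration is untouched.

Step 13
Reactants: 24 (diacetate diethyl acetal, as above)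
Product: 25 methyl (E)-4-[(1S,2R,3R,6S)-3-acetoxy-6-[(1S,4E)-1-acetoxy-5-chloro-4-methyl-6-oxohex-4-en-1-yl]-2,6-dimethylcyclohex-4-en-1-yl]-3-[(4-methoxybenzyl)oxy]-2-methyl-4-oxobut-2-enoate
Conditions: PPTS (0.3 equiv), acetone–H2O 9:1, 50 °C
Reagents that add atoms: water, O
Why: Mild acid-catalysed acetal hydrolysis unveils the α-chloro enal; the acetates and the doubly acceptor-substituted PMB enol ether are stable to PPTS.

Step 14
Reactants: 25 (α-chloro enal/ene-dione ester, as above)
Product: 28 tricyclic 8-O-PMB 9-oxo lactone (ten-membered ring and 19,7-lactone closed; stereocentres 1, 2, 7, 8, 10, 11, 12, 17 as in the target), via copper enolate 26 (not isolated), via copper aldolate 27 (not isolated)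
Conditions: [(Ph3P)CuH]6 (1.5 equiv CuH), DTBM-SEGPHOS (1.6 equiv) as the enantiomer that leads to 17R, toluene, 2 mM, −40 → 0 °C; aq NH4Cl
Reagents that add atoms: none
Why: Proposed new method: ligand-controlled copper hydride adds to C17 of the s-cis ene-dione (β to the ketone; the C8 alkoxy group deactivates the other terminus), setting C17 under reagent control and giving the copper enolate with C17 cis to O9; A(1,3) strain puts H10 in the enolate plane so the aldehyde, tethered through C1, can reach only one face of C8, a closed Zimmerman–Traxler aldol then gives C8 and C7 as in the target (O7 syn to C17), and the C7 copper alkoxide closes the γ-lactone on the methyl ester, which also blocks retro-aldol; the closest known reactions are copper hydride reductive aldol cyclisations and Reformatsky-type metal-enolate aldol closures of medium rings.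

Step 15
Reactants: 28 (tricyclic 9-ketone, as above)
Product: 29 8-O-PMB ether of the target (9S alcohol; all other stereocentres as in the target)
Conditions: NaBH4, MeOH–CH2Cl2, −40 °C
Reagents that add atoms: none
Why: Non-chelating borohydride reduction under polar Felkin–Anh control: hydride attacks C9 anti to the C8–O bond in the ring conformer with C7 and C10 transoid, giving the 8,9-trans diol relationship; acetates and lactone are inert at −40 °C.

Step 16
Reactants: 29 (8-O-PMB ether, as above)
Product: 30 (1S,2S,5E,7R,8R,9S,10S,11R,12R,17R)-2,12-diacetoxy-6-chloro-8,9-dihydroxybriara-5,13-dien-19-oic acid 19,7-lactone (CNP0296164.1)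
Conditions: DDQ, CH2Cl2–pH 7 buffer 10:1, 0 °C
Reagents that add atoms: none
Why: Oxidative cleavage of the PMB ether with DDQ (single-electron oxidation to the benzylic oxocarbenium ion, then hydrolysis) frees the tertiary 8-OH without touching acetates, lactone or chloroalkene.

**Compound list**
1 | pent-1-en-3-one | CCC(=O)C=C | starting material
2 | (Z)-triisopropyl(penta-1,3-dien-3-yloxy)silane | C=C/C(O[Si](C(C)C)(C(C)C)C(C)C)=C/C | intermediate
3 | ethyl (E)-3-methyl-4-oxobut-2-enoate | CCOC(=O)/C=C(\C)C=O | starting material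
4 | ethyl (1S,2R,6S)-6-formyl-2,6-dimethyl-3-[(triisopropylsilyl)oxy]cyclohex-3-ene-1-carboxylate | C[C@]1(C=O)CC=C(O[Si](C(C)C)(C(C)C)C(C)C)[C@H](C)[C@@H]1C(=O)OCC | intermediate
5 | 3,3-diethoxyprop-1-yne | CCOC(OCC)C#C | starting material
6 | oxirane | C1CO1 | starting material
7 | lithium 3,3-diethoxyprop-1-yn-1-ide | [Li]C#CC(OCC)OCC | intermediate (not isolated)
8 | 5,5-diethoxypent-3-yn-1-ol | OCCC#CC(OCC)OCC | intermediate
9 | 5-bromo-1,1-diethoxypent-2-yne | BrCCC#CC(OCC)OCC | intermediate
10 | [(E)-5-bromo-1,1-diethoxy-3-methylpent-2-en-2-yl]copper (CH3 cis to Cu) | BrCC/C(C)=C(/[Cu])C(OCC)OCC | intermediate (not isolated)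
11 | (E)-5-bromo-2-chloro-1,1-diethoxy-3-methylpent-2-ene | BrCC/C(C)=C(/Cl)C(OCC)OCC | intermediate
12 | [(E)-4-chloro-5,5-diethoxy-3-methylpent-3-en-1-yl]magnesium bromide | Br[Mg]CC/C(C)=C(/Cl)C(OCC)OCC | intermediate (not isolated)
13 | ethyl (1S,2R,6S)-6-[(1S,4E)-5-chloro-6,6-diethoxy-1-hydroxy-4-methylhex-4-en-1-yl]-2,6-dimethyl-3-[(triisopropylsilyl)oxy]cyclohex-3-ene-1-carboxylate | C[C@]1([C@@H](O)CC/C(C)=C(/Cl)C(OCC)OCC)CC=C(O[Si](C(C)C)(C(C)C)C(C)C)[C@H](C)[C@@H]1C(=O)OCC | intermediate
14 | ethyl (1S,2R,6S)-6-[(1S,4E)-5-chloro-6,6-diethoxy-1-hydroxy-4-methylhex-4-en-1-yl]-2,6-dimethyl-3-oxocyclohex-4-ene-1-carboxylate | C[C@]1([C@@H](O)CC/C(C)=C(/Cl)C(OCC)OCC)C=CC(=O)[C@H](C)[C@@H]1C(=O)OCC | intermediate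
15 | ethyl (1S,2R,3S,6S)-6-[(1S,4E)-5-chloro-6,6-diethoxy-1-hydroxy-4-methylhex-4-en-1-yl]-3-hydroxy-2,6-dimethylcyclohex-4-ene-1-carboxylate (12-epi alcohol) | C[C@]1([C@@H](O)CC/C(C)=C(/Cl)C(OCC)OCC)C=C[C@H](O)[C@H](C)[C@@H]1C(=O)OCC | intermediate
16 | methyl propanoate | CCC(=O)OC | starting material
17 | methyl formate | COC=O | starting material
18 | sodium 3-methoxy-2-methyl-3-oxoprop-1-en-1-olate | [Na+].[O-]C=C(C)C(=O)OC | intermediate (not isolated)
19 | methyl (E)-3-[(4-methoxybenzyl)oxy]-2-methylprop-2-enoate | COC(=O)/C(C)=C/OCc1ccc(OC)cc1 | intermediate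
20 | methyl 3-lithio-3-[(4-methoxybenzyl)oxy]-2-methylprop-2-enoate (Li cis to the ester) | COC(=O)/C(C)=C(\[Li])OCc1ccc(OC)cc1 | intermediate (not isolated)
21 | bis(chloromagnesium) 2,12-dialkoxide of 15 | C[C@]1([C@@H](O[Mg]Cl)CC/C(C)=C(/Cl)C(OCC)OCC)C=C[C@H](O[Mg]Cl)[C@H](C)[C@@H]1C(=O)OCC | intermediate (not isolated)
22 | methyl (E)-4-[(1S,2R,3S,6S)-6-[(1S,4E)-5-chloro-6,6-diethoxy-1-hydroxy-4-methylhex-4-en-1-yl]-3-hydroxy-2,6-dimethylcyclohex-4-en-1-yl]-3-[(4-methoxybenzyl)oxy]-2-methyl-4-oxobut-2-enoate | C[C@]1([C@@H](O)CC/C(C)=C(/Cl)C(OCC)OCC)C=C[C@H](O)[C@H](C)[C@@H]1C(=O)/C(OCc1ccc(OC)cc1)=C(/C)C(=O)OC | intermediate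
23 | 12-acetate of 22 with C12 inverted (3R on the ring; 2-OH free) | C[C@]1([C@@H](O)CC/C(C)=C(/Cl)C(OCC)OCC)C=C[C@@H](OC(C)=O)[C@H](C)[C@@H]1C(=O)/C(OCc1ccc(OC)cc1)=C(/C)C(=O)OC | intermediate
24 | 2,12-diacetate diethyl acetal | C[C@]1([C@@H](OC(C)=O)CC/C(C)=C(/Cl)C(OCC)OCC)C=C[C@@H](OC(C)=O)[C@H](C)[C@@H]1C(=O)/C(OCc1ccc(OC)cc1)=C(/C)C(=O)OC | intermediate
25 | 2,12-diacetate α-chloro enal/ene-dione ester (cascade substrate) | C[C@]1([C@@H](OC(C)=O)CC/C(C)=C(/Cl)C=O)C=C[C@@H](OC(C)=O)[C@H](C)[C@@H]1C(=O)/C(OCc1ccc(OC)cc1)=C(/C)C(=O)OC | intermediate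
26 | copper enolate of 25 after hydride addition at C17 (O9–Cu, C9=C8, C17 cis to O9, 17R; phosphine on Cu omitted) | C[C@]1([C@@H](OC(C)=O)CC/C(C)=C(/Cl)C=O)C=C[C@@H](OC(C)=O)[C@H](C)[C@@H]1/C(O[Cu])=C(\OCc1ccc(OC)cc1)[C@@H](C)C(=O)OC | intermediate (not isolated)
27 | C7 copper alkoxide of the ten-membered aldol (C7–C8 formed, methyl ester still open; phosphine on Cu omitted) | CC(=O)O[C@H]1CC/C(C)=C(/Cl)[C@H](O[Cu])[C@@](OCc3ccc(OC)cc3)([C@@H](C)C(=O)OC)C(=O)[C@H]2[C@@H](C)[C@H](OC(C)=O)C=C[C@@]21C | intermediate (not isolated)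
28 | tricyclic 8-O-PMB 9-oxo 19,7-lactone | CC(=O)O[C@H]1CC/C(C)=C(/Cl)[C@@H]2OC(=O)[C@H](C)[C@@]2(OCc3ccc(OC)cc3)C(=O)[C@H]2[C@@H](C)[C@H](OC(C)=O)C=C[C@@]21C | intermediate
29 | 8-O-PMB ether of the target (9S-OH) | CC(=O)O[C@H]1CC/C(C)=C(/Cl)[C@@H]2OC(=O)[C@H](C)[C@@]2(OCc3ccc(OC)cc3)[C@@H](O)[C@H]2[C@@H](C)[C@H](OC(C)=O)C=C[C@@]21C | intermediate
30 | (1S,2S,5E,7R,8R,9S,10S,11R,12R,17R)-2,12-diacetoxy-6-chloro-8,9-dihydroxybriara-5,13-dien-19-oic acid 19,7-lactone | CC(=O)O[C@H]1CC/C(C)=C(/Cl)[C@@H]2OC(=O)[C@H](C)[C@@]2(O)[C@@H](O)[C@H]2[C@@H](C)[C@H](OC(C)=O)C=C[C@@]21C | target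

**Totals and risks**

Total step count: 16. Longest linear sequence: 13 steps (from 5 and 6 through steps 3–8 and 10–16 to 30).

The three steps most likely to fail:

Step 14 is the largest risk. A copper enolate has not been shown to close a ten-membered ring by aldol addition; hydride addition to a tetrasubstituted ene-dione may be slow; and the enal could be reduced competitively. The fallback separates hydride delivery from C–C bond formation. It sets out from 25: conjugate reduction with the same ligated CuH in the presence of Me3SiCl at −78 °C traps the enolate as the trimethylsilyl enol ether F1. BF3·OEt2 in CH2Cl2 at −78 °C under high dilution then closes the ten-membered ring by an intramolecular Mukaiyama aldol addition (open transition state) to give the hydroxy ester F2. Camphorsulfonic acid closes the lactone, and the route is rejoined at 28.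

Step 10 may fail because the β-lithioacrylate 20 is stable only at very low temperature and the ring ester is hindered, so acylation may be slow or may not stop cleanly at the ketone. The fallback changes the acyl donor. It sets out from 15: MeNH(OMe)·HCl with i-PrMgCl converts the ester into the Weinreb amide F3, which takes up one equivalent of 20 through a stable chelated tetrahedral intermediate, and the route is rejoined at 22.

Step 15 may give the wrong C9 epimer, because the facial selectivity at a ketone inside the ten-membered ring depends on a ring conformation that is only predicted. The fallback reverses the order of the last two steps and changes the control element. It sets out from 28: DDQ first frees the tertiary alcohol to give the α-hydroxy ketone F4, and Me4NBH(OAc)3 in MeCN–AcOH at −20 °C then delivers hydride intramolecularly from the boron bound to the 8-oxygen, i.e. to the face opposite to the one used by NaBH4. This arrives directly at 30.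

Further compounds
F1 | step 14 | trimethylsilyl enol ether of 25 after hydride addition at C17 (C9(OSiMe3)=C8) | C[C@]1([C@@H](OC(C)=O)CC/C(C)=C(/Cl)C=O)C=C[C@@H](OC(C)=O)[C@H](C)[C@@H]1/C(O[Si](C)(C)C)=C(\OCc1ccc(OC)cc1)[C@@H](C)C(=O)OC
F2 | step 14 | ten-membered 7-hydroxy-9-oxo methyl ester (aldol before lactonisation) | CC(=O)O[C@H]1CC/C(C)=C(/Cl)[C@H](O)[C@@](OCc3ccc(OC)cc3)([C@@H](C)C(=O)OC)C(=O)[C@H]2[C@@H](C)[C@H](OC(C)=O)C=C[C@@]21C
F3 | step 10 | N-methoxy-N-methyl amide of 15 at C9 | C[C@]1([C@@H](O)CC/C(C)=C(/Cl)C(OCC)OCC)C=C[C@H](O)[C@H](C)[C@@H]1C(=O)N(C)OC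
F4 | step 15 | 8-hydroxy-9-oxo tricyclic lactone | CC(=O)O[C@H]1CC/C(C)=C(/Cl)[C@@H]2OC(=O)[C@H](C)[C@@]2(O)C(=O)[C@H]2[C@@H](C)[C@H](OC(C)=O)C=C[C@@]21C
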